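**Retrosynthetic overview**
1. The strategy rests on the pentasubstituted phloroglucinol ring. Its C-alkylated carbon lies between the two C–OH carbons and para to the C–OMe carbon, and it is bonded to an acid-labile benzylic, allylic CH stereocentre that stands 1,3 to the carbinol. The ring is therefore grown around that stereocentre instead of being alkylated by it.
2. Calyxin A ⇐ global desilylation ⇐ carbonylative Suzuki coupling (aryl iodide + CO + (E)-styrylboronate) for the chalcone arm ⇐ mono-iodination of a symmetric bis-silylated 2-alkyl-5-methoxyresorcinol.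
3. Benzene ring ⇐ benzannulation of 3-methoxycyclobutenone with a chiral triisopropylsiloxyalkyne, whose two alkyne carbons become the alkylated carbon and one C–O carbon.
4. Siloxyalkyne ⇐ ynolate from an α,α-dibromo δ-lactone ⇐ trans-4-styryl-6-arylethyl lactone ⇐ rhodium conjugate addition to a dihydropyranone ⇐ asymmetric hetero-Diels–Alder adduct of a 3-arylpropanal and 1-methoxybutadiene.
5. Ring order: the dihydropyran first (stereochemical template, opened again when the ynolate forms), then the benzene ring by benzannulation; the chalcone arm is attached last.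

Key step: step 13

Remark: all phenols are carried as triisopropylsilyl (TIPS) ethers instead of a TBS/TIPS mix, because aryl TBS ethers are marginal under the aqueous base of the two boron couplings; Ar = 4-(triisopropylsilyloxy)phenyl in the names below.
Remark: cyclobutane-1,3-dione (present mainly as its enol) is taken as a purchasable material.

**Step 1**
Reactants: 1 methyl 3-(4-hydroxyphenyl)propanoate
Product: 2 methyl 3-Ar-propanoate
Conditions: i-Pr3SiCl, imidazole, DMF, rt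
Reagents that add atoms: triisopropylsilyl chloride, CC(C)[Si](Cl)(C(C)C)C(C)C
Why: Imidazole-promoted O-silylation of the phenol; the aryl TIPS ether should withstand the organolithium, enolate and mildly basic coupling steps ahead and fall to fluoride at the end.

**Step 2**
Reactants: 2 methyl 3-Ar-propanoate
Product: 3 3-Ar-propanal
Conditions: i-Bu2AlH (1.1 equiv), CH2Cl2, −78 °C; MeOH quench, aq. potassium sodium tartrate
Reagents that add atoms: none
Why: Partial reduction of the ester at −78 °C should stop at the aluminium hemiacetal stage and release the aldehyde only on work-up.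

**Step 3**
Reactants: 3 3-Ar-propanal; 4 (E)-1-methoxybuta-1,3-diene
Product: 5 (2S,6S)-2-methoxy-6-(2-Ar-ethyl)-5,6-dihydro-2H-pyran (cis)
Conditions: [CrCl(L)] (3 mol %; trivalent chromium; L = dianion of (1R,2S)-1-[(3-(1-adamantyl)-2-hydroxy-5-methylbenzylidene)amino]indan-2-ol), 4 Å molecular sieves, 4 (2 equiv), neat, rt
Reagents that add atoms: none
Why: Catalytic asymmetric hetero-Diels–Alder reaction in which the chiral chromium Lewis acid binds the aldehyde and the diene adds endo to one carbonyl face, which sets C6 (S, the future carbinol) and the cis 2,6-relationship; the (1R,2S) ligand is expected by analogy to give this sense, and the mirror-image catalyst is used if the sense proves opposite.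

**Step 4**
Reactants: 5 (2S,6S)-2-methoxy-6-(2-Ar-ethyl)-5,6-dihydro-2H-pyran
Product: 7 (S)-6-(2-Ar-ethyl)-5,6-dihydro-2H-pyran-2-one, via lactol 6 (not isolated)
Conditions: PPTS (cat.), acetone/H2O, rt; extractive work-up; then PhI(OAc)2, TEMPO (cat.), CH2Cl2, rt
Reagents that add atoms: water, O
Why: Mild acid hydrolysis of the allylic mixed acetal should give lactol 6, which the oxoammonium species from TEMPO and PhI(OAc)2 oxidizes to the unsaturated lactone; C6 is not involved and the aryl silyl ether tolerates both stages.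

**Step 5**
Reactants: 8 4-hydroxybenzaldehyde
Product: 9 4-(triisopropylsilyloxy)benzaldehyde
Conditions: i-Pr3SiCl, imidazole, DMF, rt
Reagents that add atoms: triisopropylsilyl chloride, CC(C)[Si](Cl)(C(C)C)C(C)C
Why: Standard phenol silylation, as in step 1.

**Step 6**
Reactants: 9 4-(triisopropylsilyloxy)benzaldehyde
Product: 10 1-ethynyl-4-(triisopropylsilyloxy)benzene
Conditions: Me3SiCHN2, n-BuLi, THF, −78 °C; then 9, −78 °C → rt
Reagents that add atoms: (trimethylsilyl)diazomethane, C[Si](C)(C)C=[N+]=[N-]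
Why: Colvin homologation of an aromatic aldehyde to the terminal alkyne with lithiated (trimethylsilyl)diazomethane; it avoids the methanolic carbonate of the Ohira–Bestmann variant, which could cleave the silyl ether of this electron-poor phenol.

**Step 7**
Reactants: 10 1-ethynyl-4-(triisopropylsilyloxy)benzene
Product: 11 (E)-2-(2-Ar-vinyl)-4,4,5,5-tetramethyl-1,3,2-dioxaborolane
Conditions: pinacolborane, Cp2Zr(H)Cl (5 mol %), Et3N (10 mol %), neat, 60 °C
Reagents that add atoms: pinacolborane, CC1(C)OBOC1(C)C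
Why: Zirconium-catalysed hydroboration of a terminal alkyne is a syn, anti-Markovnikov addition and should give the (E)-alkenylboronate used for both styryl units.

**Step 8**
Reactants: 7 (S)-6-(2-Ar-ethyl)-5,6-dihydro-2H-pyran-2-one; 11 (E)-2-(2-Ar-vinyl)-4,4,5,5-tetramethyl-1,3,2-dioxaborolane
Product: 12 (4S,6S)-4-[(E)-2-Ar-vinyl]-6-(2-Ar-ethyl)tetrahydro-2H-pyran-2-one (trans)
Conditions: [Rh(cod)OH]2 (3 mol %), K3PO4 (0.5 equiv), dioxane/H2O 10:1, 40 °C
Reagents that add atoms: none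
Why: Hayashi–Miyaura conjugate addition of an alkenylboron reagent to an unsaturated lactone; the alkenylrhodium should add to C4 from the face anti to the pseudo-equatorial C6 side chain, giving the trans lactone with the future benzylic centre, and a BINAP or chiral diene ligand of matched sense can reinforce this substrate bias.

**Step 9**
Reactants: 12 (4S,6S)-4-[(E)-2-Ar-vinyl]-6-(2-Ar-ethyl)tetrahydro-2H-pyran-2-one
Product: 14 (4R,6S)-3-bromo-4-[(E)-2-Ar-vinyl]-6-(2-Ar-ethyl)tetrahydro-2H-pyran-2-one (C3 epimers), via lithium enolate 13 (not isolated)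
Conditions: LiN(SiMe3)2 (1.1 equiv), THF, −78 °C; then BrCCl2CCl2Br, −78 °C
Reagents that add atoms: 1,2-dibromo-1,1,2,2-tetrachloroethane, BrC(Cl)(Cl)C(Cl)(Cl)Br
Why: Kinetic enolization of the lactone and bromination of the enolate by halophilic attack on a bromine donor that does not add to the electron-rich styrene; the C4 centre is β to the carbonyl and is untouched, and the C3 configuration is irrelevant.

**Step 10**
Reactants: 14 (4R,6S)-3-bromo-4-[(E)-2-Ar-vinyl]-6-(2-Ar-ethyl)tetrahydro-2H-pyran-2-one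
Product: 16 (4R,6S)-3,3-dibromo-4-[(E)-2-Ar-vinyl]-6-(2-Ar-ethyl)tetrahydro-2H-pyran-2-one, via bromo enolate 15 (not isolated)
Conditions: LiN(SiMe3)2 (1.05 equiv), THF, −78 °C; enolate cannulated into BrCCl2CCl2Br, −78 °C; cold quench
Reagents that add atoms: 1,2-dibromo-1,1,2,2-tetrachloroethane, BrC(Cl)(Cl)C(Cl)(Cl)Br
Why: The remaining α-hydrogen is the most acidic one, so a second enolate bromination should give the gem-dibromide; inverse addition and a cold quench suppress base-induced loss of HBr towards the conjugated dienyl lactone.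

**Step 11**
Reactants: 16 (4R,6S)-3,3-dibromo-4-[(E)-2-Ar-vinyl]-6-(2-Ar-ethyl)tetrahydro-2H-pyran-2-one
Product: 18 (3R,5S)-1,5-bis(triisopropylsilyloxy)-3-[(E)-2-Ar-vinyl]-7-Ar-hept-1-yne, via dilithium ynolate alkoxide 17 (not isolated)
Conditions: t-BuLi (4.1 equiv), THF, −78 → 0 °C; then i-Pr3SiOTf (2.3 equiv), −78 → 0 °C
Reagents that add atoms: triisopropylsilyl trifluoromethanesulfonate, CC(C)[Si](OS(=O)(=O)C(F)(F)F)(C(C)C)C(C)C
Why: Ynolate formation from an α,α-dibromo ester by two successive bromine–lithium exchanges, applied here to a lactone: the α-lithio enolate has its C–Li bond anti to the ring C–O bond and should expel the ring oxygen as the chain alkoxide to give 17, after which the bulky silyl triflate silylates the ynolate on oxygen and the alkoxide in the same flask; neither stereocentre is involved.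

**Step 12**
Reactants: 19 cyclobutane-1,3-dione
Product: 20 3-methoxycyclobut-2-en-1-one
Conditions: CH2N2, Et2O, 0 °C
Reagents that add atoms: diazomethane, C=[N+]=[N-]
Why: The strongly acidic enol of the 1,3-dione should be O-methylated by diazomethane without any nucleophile that could open the strained ring.

**Step 13**
Reactants: 18 (3R,5S)-1,5-bis(triisopropylsilyloxy)-3-[(E)-2-Ar-vinyl]-7-Ar-hept-1-yne; 20 3-methoxycyclobut-2-en-1-one
Product: 25 2-[(1E,3R,5S)-1,7-di-Ar-5-(triisopropylsilyloxy)hept-1-en-3-yl]-5-methoxy-3-(triisopropylsilyloxy)phenol, via vinylketene 21 (not isolated), via vinylcyclobutenone 22 (not isolated), via dienylketene 23 (not isolated), via cyclohexadienone 24 (not isolated)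
Conditions: degassed toluene, sealed vessel, 18 at 80 °C, 20 (1.5 equiv) added slowly, then 110 °C
Reagents that add atoms: none
Why: On heating, 20 should open reversibly by 4π electrocyclic cleavage to 3-methoxyvinylketene 21, whose ketene C=C adds to the alkyne of 18 in a (2+2) cycloaddition to give 22; a second 4π opening gives dienylketene 23, and 6π electrocyclization to 24 followed by tautomerization delivers phenol 25. The closest known reaction type is the Danheiser benzannulation of a cyclobutenone with a trialkylsiloxyalkyne, here with a 3-alkoxycyclobutenone and a branched skipped-enyne alkyne as untried partners. The cycloaddition bonds the ketene carbonyl carbon to the chain-bearing alkyne carbon and the ketene CH carbon to the oxygen-bearing alkyne carbon, and the benzene ring is then closed by a thermal disrotatory 6π electrocyclization that joins the former carbonyl carbon to the CH2 terminus. No stereocentre is created: the propargylic (R) centre and the (S) carbinol are spectators of a neutral pericyclic cascade and never pass through a cation, a carbanion or an enol. The step needs regioselectivity in the (2+2) event and chemoselectivity for the alkyne over the styrene, and both follow from the polarization of the siloxyalkyne, whose chain-bearing carbon is the nucleophilic terminus that attacks the ketene carbonyl carbon; this places the chain between two oxygenated carbons and para to OMe. Slow addition of 20 keeps the ketene concentration low, so that acylation of the hindered product phenol should stay minor.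

**Step 14**
Reactants: 25 2-[(1E,3R,5S)-1,7-di-Ar-5-(triisopropylsilyloxy)hept-1-en-3-yl]-5-methoxy-3-(triisopropylsilyloxy)phenol
Product: 26 2-[(1E,3R,5S)-1,7-di-Ar-5-(triisopropylsilyloxy)hept-1-en-3-yl]-5-methoxy-1,3-bis(triisopropylsilyloxy)benzene
Conditions: i-Pr3SiOTf, 2,6-lutidine, CH2Cl2, 0 °C → rt
Reagents that add atoms: triisopropylsilyl trifluoromethanesulfonate, CC(C)[Si](OS(=O)(=O)C(F)(F)F)(C(C)C)C(C)C
Why: Silylation of the hindered phenol with a silyl triflate and a non-nucleophilic base, under conditions that stay non-acidic towards the styrene; it makes the two open ring CH positions equivalent and masks the phenol for the palladium step.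

**Step 15**
Reactants: 26 2-[(1E,3R,5S)-1,7-di-Ar-5-(triisopropylsilyloxy)hept-1-en-3-yl]-5-methoxy-1,3-bis(triisopropylsilyloxy)benzene
Product: 27 4-iodo-5-methoxy-2-[(1E,3R,5S)-1,7-di-Ar-5-(triisopropylsilyloxy)hept-1-en-3-yl]-1,3-bis(triisopropylsilyloxy)benzene
Conditions: N-iodosuccinimide (1.05 equiv), MeCN/CH2Cl2, 0 °C, dark
Reagents that add atoms: N-iodosuccinimide, O=C1CCC(=O)N1I
Why: Electrophilic aromatic iodination; the tri-oxygenated ring is by far the most electron-rich arene, its two open positions are equivalent, and the first iodine should hinder and deactivate the ring against a second.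

**Step 16**
Reactants: 27 4-iodo-5-methoxy-2-[(1E,3R,5S)-1,7-di-Ar-5-(triisopropylsilyloxy)hept-1-en-3-yl]-1,3-bis(triisopropylsilyloxy)benzene; 11 (E)-2-(2-Ar-vinyl)-4,4,5,5-tetramethyl-1,3,2-dioxaborolane
Product: 28 (E)-1-{6-methoxy-3-[(1E,3R,5S)-1,7-di-Ar-5-(triisopropylsilyloxy)hept-1-en-3-yl]-2,4-bis(triisopropylsilyloxy)phenyl}-3-Ar-prop-2-en-1-one (hexakis-TIPS calyxin A)
Conditions: CO (1 atm), [PdCl2(IPr)(3-chloropyridine)] (3 mol %; IPr = 1,3-bis(2,6-diisopropylphenyl)imidazol-2-ylidene), K2CO3, H2O (3 equiv), anisole, 80 °C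
Reagents that add atoms: carbon monoxide, [C-]#[O+]
Why: Carbonylative Suzuki–Miyaura coupling: oxidative addition of the aryl iodide, CO insertion (favoured for a di-ortho-substituted, electron-rich arylpalladium, where direct transmetalation is slow) and transmetalation of the alkenylboronate with retention should give the (E)-enone, with CO supplying the ketone carbon.

**Step 17**
Reactants: 28 hexakis-TIPS calyxin A
Product: 29 calyxin A, (E)-1-{2,4-dihydroxy-3-[(1E,3R,5S)-5-hydroxy-1,7-bis(4-hydroxyphenyl)hept-1-en-3-yl]-6-methoxyphenyl}-3-(4-hydroxyphenyl)prop-2-en-1-one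
Conditions: Bu4NF/AcOH (1:1, excess), THF, 0 °C → rt (gentle warming if the alkyl silyl ether lags)
Reagents that add atoms: none
Why: Acetic acid-buffered fluoride should cleave the five aryl silyl ethers and, more slowly, the secondary alkyl silyl ether, while the buffer keeps the freed 2'-hydroxychalcone from closing to a flavanone and spares the benzylic, allylic stereocentre and the hydroxystyrene.

**Compound list**
1 | methyl 3-(4-hydroxyphenyl)propanoate | COC(=O)CCc1ccc(O)cc1 | starting material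
2 | methyl 3-[4-(triisopropylsilyloxy)phenyl]propanoate | COC(=O)CCc1ccc(O[Si](C(C)C)(C(C)C)C(C)C)cc1 | intermediate
3 | 3-[4-(triisopropylsilyloxy)phenyl]propanal | O=CCCc1ccc(O[Si](C(C)C)(C(C)C)C(C)C)cc1 | intermediate
4 | (E)-1-methoxybuta-1,3-diene | CO/C=C/C=C | starting material
5 | (2S,6S)-2-methoxy-6-(2-Ar-ethyl)-5,6-dihydro-2H-pyran (cis) | CO[C@@H]1C=CC[C@H](CCc2ccc(O[Si](C(C)C)(C(C)C)C(C)C)cc2)O1 | intermediate
6 | (6S)-6-(2-Ar-ethyl)-5,6-dihydro-2H-pyran-2-ol (lactol, anomers) | OC1C=CC[C@H](CCc2ccc(O[Si](C(C)C)(C(C)C)C(C)C)cc2)O1 | intermediate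
7 | (S)-6-(2-Ar-ethyl)-5,6-dihydro-2H-pyran-2-one | O=C1C=CC[C@H](CCc2ccc(O[Si](C(C)C)(C(C)C)C(C)C)cc2)O1 | intermediate
8 | 4-hydroxybenzaldehyde | O=Cc1ccc(O)cc1 | starting material
9 | 4-(triisopropylsilyloxy)benzaldehyde | O=Cc1ccc(O[Si](C(C)C)(C(C)C)C(C)C)cc1 | intermediate
10 | 1-ethynyl-4-(triisopropylsilyloxy)benzene | C#Cc1ccc(O[Si](C(C)C)(C(C)C)C(C)C)cc1 | intermediate
11 | (E)-2-(2-Ar-vinyl)-4,4,5,5-tetramethyl-1,3,2-dioxaborolane | CC1(C)OB(/C=C/c2ccc(O[Si](C(C)C)(C(C)C)C(C)C)cc2)OC1(C)C | intermediate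
12 | (4S,6S)-4-[(E)-2-Ar-vinyl]-6-(2-Ar-ethyl)tetrahydro-2H-pyran-2-one (trans) | O=C1C[C@@H](/C=C/c2ccc(O[Si](C(C)C)(C(C)C)C(C)C)cc2)C[C@H](CCc2ccc(O[Si](C(C)C)(C(C)C)C(C)C)cc2)O1 | intermediate
13 | lithium enolate of lactone 12 | [Li+].[O-]C1=C[C@@H](/C=C/c2ccc(O[Si](C(C)C)(C(C)C)C(C)C)cc2)C[C@H](CCc2ccc(O[Si](C(C)C)(C(C)C)C(C)C)cc2)O1 | intermediate
14 | (4R,6S)-3-bromo-4-[(E)-2-Ar-vinyl]-6-(2-Ar-ethyl)tetrahydro-2H-pyran-2-one (C3 epimers) | O=C1C(Br)[C@@H](/C=C/c2ccc(O[Si](C(C)C)(C(C)C)C(C)C)cc2)C[C@H](CCc2ccc(O[Si](C(C)C)(C(C)C)C(C)C)cc2)O1 | intermediate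
15 | lithium enolate of bromolactone 14 | [Li+].[O-]C1=C(Br)[C@@H](/C=C/c2ccc(O[Si](C(C)C)(C(C)C)C(C)C)cc2)C[C@H](CCc2ccc(O[Si](C(C)C)(C(C)C)C(C)C)cc2)O1 | intermediate
16 | (4R,6S)-3,3-dibromo-4-[(E)-2-Ar-vinyl]-6-(2-Ar-ethyl)tetrahydro-2H-pyran-2-one | O=C1C(Br)(Br)[C@@H](/C=C/c2ccc(O[Si](C(C)C)(C(C)C)C(C)C)cc2)C[C@H](CCc2ccc(O[Si](C(C)C)(C(C)C)C(C)C)cc2)O1 | intermediate
17 | dilithium (3R,5S)-3-[(E)-2-Ar-vinyl]-7-Ar-hept-1-yne-1,5-diolate (ynolate alkoxide) | [Li+].[Li+].[O-]C#C[C@@H](/C=C/c1ccc(O[Si](C(C)C)(C(C)C)C(C)C)cc1)C[C@@H]([O-])CCc1ccc(O[Si](C(C)C)(C(C)C)C(C)C)cc1 | intermediate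
18 | (3R,5S)-1,5-bis(triisopropylsilyloxy)-3-[(E)-2-Ar-vinyl]-7-Ar-hept-1-yne | CC(C)[Si](C(C)C)(C(C)C)OC#C[C@@H](/C=C/c1ccc(O[Si](C(C)C)(C(C)C)C(C)C)cc1)C[C@@H](O[Si](C(C)C)(C(C)C)C(C)C)CCc1ccc(O[Si](C(C)C)(C(C)C)C(C)C)cc1 | intermediate
19 | cyclobutane-1,3-dione | O=C1CC(=O)C1 | starting material
20 | 3-methoxycyclobut-2-en-1-one | COC1=CC(=O)C1 | intermediate
21 | 3-methoxybuta-1,3-dien-1-one (vinylketene) | C=C(OC)C=C=O | intermediate
22 | 2-[(1E,3R,5S)-1,7-di-Ar-5-(triisopropylsilyloxy)hept-1-en-3-yl]-4-(1-methoxyvinyl)-3-(triisopropylsilyloxy)cyclobut-2-en-1-one (C4 epimers) | O=C1C([C@@H](/C=C/c2ccc(O[Si](C(C)C)(C(C)C)C(C)C)cc2)C[C@@H](O[Si](C(C)C)(C(C)C)C(C)C)CCc2ccc(O[Si](C(C)C)(C(C)C)C(C)C)cc2)=C(O[Si](C(C)C)(C(C)C)C(C)C)C1C(OC)=C | intermediate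
23 | 2-[(1E,3R,5S)-1,7-di-Ar-5-(triisopropylsilyloxy)hept-1-en-3-yl]-5-methoxy-3-(triisopropylsilyloxy)hexa-1,3,5-trien-1-one (dienylketene, ketene and methoxyvinyl ends cis) | O=C=C([C@@H](/C=C/c1ccc(O[Si](C(C)C)(C(C)C)C(C)C)cc1)C[C@@H](O[Si](C(C)C)(C(C)C)C(C)C)CCc1ccc(O[Si](C(C)C)(C(C)C)C(C)C)cc1)/C(O[Si](C(C)C)(C(C)C)C(C)C)=C\C(OC)=C | intermediate
24 | 2-[(1E,3R,5S)-1,7-di-Ar-5-(triisopropylsilyloxy)hept-1-en-3-yl]-5-methoxy-3-(triisopropylsilyloxy)cyclohexa-2,4-dien-1-one | O=C1CC(OC)=CC(O[Si](C(C)C)(C(C)C)C(C)C)=C1[C@@H](/C=C/c1ccc(O[Si](C(C)C)(C(C)C)C(C)C)cc1)C[C@@H](O[Si](C(C)C)(C(C)C)C(C)C)CCc1ccc(O[Si](C(C)C)(C(C)C)C(C)C)cc1 | intermediate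
25 | 2-[(1E,3R,5S)-1,7-di-Ar-5-(triisopropylsilyloxy)hept-1-en-3-yl]-5-methoxy-3-(triisopropylsilyloxy)phenol | COc1cc(O)c([C@@H](/C=C/c2ccc(O[Si](C(C)C)(C(C)C)C(C)C)cc2)C[C@@H](O[Si](C(C)C)(C(C)C)C(C)C)CCc2ccc(O[Si](C(C)C)(C(C)C)C(C)C)cc2)c(O[Si](C(C)C)(C(C)C)C(C)C)c1 | intermediate
26 | 2-[(1E,3R,5S)-1,7-di-Ar-5-(triisopropylsilyloxy)hept-1-en-3-yl]-5-methoxy-1,3-bis(triisopropylsilyloxy)benzene | COc1cc(O[Si](C(C)C)(C(C)C)C(C)C)c([C@@H](/C=C/c2ccc(O[Si](C(C)C)(C(C)C)C(C)C)cc2)C[C@@H](O[Si](C(C)C)(C(C)C)C(C)C)CCc2ccc(O[Si](C(C)C)(C(C)C)C(C)C)cc2)c(O[Si](C(C)C)(C(C)C)C(C)C)c1 | intermediate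
27 | 4-iodo-5-methoxy-2-[(1E,3R,5S)-1,7-di-Ar-5-(triisopropylsilyloxy)hept-1-en-3-yl]-1,3-bis(triisopropylsilyloxy)benzene | COc1cc(O[Si](C(C)C)(C(C)C)C(C)C)c([C@@H](/C=C/c2ccc(O[Si](C(C)C)(C(C)C)C(C)C)cc2)C[C@@H](O[Si](C(C)C)(C(C)C)C(C)C)CCc2ccc(O[Si](C(C)C)(C(C)C)C(C)C)cc2)c(O[Si](C(C)C)(C(C)C)C(C)C)c1I | intermediate
28 | hexakis-TIPS calyxin A | COc1cc(O[Si](C(C)C)(C(C)C)C(C)C)c([C@@H](/C=C/c2ccc(O[Si](C(C)C)(C(C)C)C(C)C)cc2)C[C@@H](O[Si](C(C)C)(C(C)C)C(C)C)CCc2ccc(O[Si](C(C)C)(C(C)C)C(C)C)cc2)c(O[Si](C(C)C)(C(C)C)C(C)C)c1C(=O)/C=C/c1ccc(O[Si](C(C)C)(C(C)C)C(C)C)cc1 | intermediate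
29 | calyxin A | COc1cc(O)c([C@@H](/C=C/c2ccc(O)cc2)C[C@@H](O)CCc2ccc(O)cc2)c(O)c1C(=O)/C=C/c1ccc(O)cc1 | target

**Totals**
Total step count: 17. Longest linear sequence: 13 steps (steps 1–4, 8–11 and 13–17).

**Three steps most likely to fail**

Step 13 (benzannulation). Ring opening of the vinylogous ester 20 may need a temperature at which the siloxyalkyne rearranges or is consumed by other pathways, and excess ketene may acylate the product phenol, so the cascade could stall or waste the chiral alkyne. The fallback sets out from 18 and comes back at 25, and it generates the same vinylketene 21 at room temperature by a photochemical Wolff rearrangement. Purchased 3,3-dimethoxybutan-2-one F1 should lose methanol on heating with catalytic TsOH to give 3-methoxybut-3-en-2-one F2. Enolization with LiN(SiMe3)2 and acylation with 2,2,2-trifluoroethyl trifluoroacetate gives 1,1,1-trifluoro-5-methoxyhex-5-ene-2,4-dione F3, and detrifluoroacetylative diazo transfer (MsN3, Et3N, aqueous MeCN) gives 1-diazo-3-methoxybut-3-en-2-one F4. Irradiation of F4 with 18 in CH2Cl2 at rt (Pyrex-filtered medium-pressure mercury lamp), then warming to 80 °C to drive the 4π opening and 6π closure, should deliver 25 through 22, 23 and 24.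

Step 11 (ynolate from the dibromolactone). The second bromine–lithium exchange may be incomplete, t-BuLi may add to the styrene, or silylation may occur on carbon, after which the tethered alkoxide would re-close onto the ketene and return a lactone. The fallback sets out from 12 and comes back at 18, and it forms the ynolate on an acyclic α,α-dibromo ester, the substrate class on which this reaction is established, with the carbinol already capped. Lactone 12 is opened with catalytic K2CO3 in MeOH at 0 °C to methyl (3S,5S)-5-hydroxy-3-[(E)-2-Ar-vinyl]-7-Ar-heptanoate F5, which is silylated at once (i-Pr3SiOTf, 2,6-lutidine) to methyl (3S,5S)-5-(triisopropylsilyloxy)-3-[(E)-2-Ar-vinyl]-7-Ar-heptanoate F6. Enolization with LiN(SiMe3)2 to the lithium ester enolate F7 and bromination with BrCCl2CCl2Br gives the methyl 2-bromo ester F8. Repetition through the lithium bromo enolate F9 gives the methyl 2,2-dibromo ester F10. Treatment with t-BuLi (4 equiv, THF, −78 → 0 °C) should then give the lithium ynolate F11 with loss of methoxide, and i-Pr3SiOTf (2.2 equiv) silylates it on oxygen to give 18.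

Step 16 (carbonylative coupling). Direct coupling may outrun CO insertion, transmetalation of the pinacol boronate to the hindered acylpalladium may be slow, or the base may strip the ortho silyl ether and let the phenoxide close onto the enone. The fallback sets out from 27 and comes back at 28, and it builds the ketone by carbonyl addition and oxidation. Iodine–lithium exchange on 27 (n-BuLi, Et2O, −78 °C, where silyl migration from oxygen to carbon should be slow) gives the aryllithium F12. This is added at −78 °C to (E)-3-Ar-acrylaldehyde F13, itself made from 9 and Ph3P=CHCHO in toluene at 80 °C. The resulting benzylic, allylic alcohol 1-aryl-3-Ar-prop-2-en-1-ol F14 (either carbinol epimer) is oxidized with MnO2 in CH2Cl2 to 28.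

**Further compounds**
F1 | step 13 | 3,3-dimethoxybutan-2-one | CC(=O)C(C)(OC)OC
F2 | step 13 | 3-methoxybut-3-en-2-one | CC(=O)C(OC)=C
F3 | step 13 | 1,1,1-trifluoro-5-methoxyhex-5-ene-2,4-dione | C=C(OC)C(=O)CC(=O)C(F)(F)F
F4 | step 13 | 1-diazo-3-methoxybut-3-en-2-one | C=C(OC)C(=O)C=[N+]=[N-]
F5 | step 11 | methyl (3S,5S)-5-hydroxy-3-[(E)-2-Ar-vinyl]-7-Ar-heptanoate | COC(=O)C[C@@H](/C=C/c1ccc(O[Si](C(C)C)(C(C)C)C(C)C)cc1)C[C@@H](O)CCc1ccc(O[Si](C(C)C)(C(C)C)C(C)C)cc1
F6 | step 11 | methyl (3S,5S)-5-(triisopropylsilyloxy)-3-[(E)-2-Ar-vinyl]-7-Ar-heptanoate | COC(=O)C[C@@H](/C=C/c1ccc(O[Si](C(C)C)(C(C)C)C(C)C)cc1)C[C@@H](O[Si](C(C)C)(C(C)C)C(C)C)CCc1ccc(O[Si](C(C)C)(C(C)C)C(C)C)cc1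
F7 | step 11 | lithium enolate of ester F6 | [Li+].[O-]C(OC)=C[C@@H](/C=C/c1ccc(O[Si](C(C)C)(C(C)C)C(C)C)cc1)C[C@@H](O[Si](C(C)C)(C(C)C)C(C)C)CCc1ccc(O[Si](C(C)C)(C(C)C)C(C)C)cc1
F8 | step 11 | methyl (3R,5S)-2-bromo-5-(triisopropylsilyloxy)-3-[(E)-2-Ar-vinyl]-7-Ar-heptanoate (C2 epimers) | COC(=O)C(Br)[C@@H](/C=C/c1ccc(O[Si](C(C)C)(C(C)C)C(C)C)cc1)C[C@@H](O[Si](C(C)C)(C(C)C)C(C)C)CCc1ccc(O[Si](C(C)C)(C(C)C)C(C)C)cc1
F9 | step 11 | lithium enolate of bromo ester F8 | [Li+].[O-]C(OC)=C(Br)[C@@H](/C=C/c1ccc(O[Si](C(C)C)(C(C)C)C(C)C)cc1)C[C@@H](O[Si](C(C)C)(C(C)C)C(C)C)CCc1ccc(O[Si](C(C)C)(C(C)C)C(C)C)cc1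
F10 | step 11 | methyl (3R,5S)-2,2-dibromo-5-(triisopropylsilyloxy)-3-[(E)-2-Ar-vinyl]-7-Ar-heptanoate | COC(=O)C(Br)(Br)[C@@H](/C=C/c1ccc(O[Si](C(C)C)(C(C)C)C(C)C)cc1)C[C@@H](O[Si](C(C)C)(C(C)C)C(C)C)CCc1ccc(O[Si](C(C)C)(C(C)C)C(C)C)cc1
F11 | step 11 | lithium (3R,5S)-5-(triisopropylsilyloxy)-3-[(E)-2-Ar-vinyl]-7-Ar-hept-1-yn-1-olate | [Li+].[O-]C#C[C@@H](/C=C/c1ccc(O[Si](C(C)C)(C(C)C)C(C)C)cc1)C[C@@H](O[Si](C(C)C)(C(C)C)C(C)C)CCc1ccc(O[Si](C(C)C)(C(C)C)C(C)C)cc1
F12 | step 16 | aryllithium from 27 | COc1cc(O[Si](C(C)C)(C(C)C)C(C)C)c([C@@H](/C=C/c2ccc(O[Si](C(C)C)(C(C)C)C(C)C)cc2)C[C@@H](O[Si](C(C)C)(C(C)C)C(C)C)CCc2ccc(O[Si](C(C)C)(C(C)C)C(C)C)cc2)c(O[Si](C(C)C)(C(C)C)C(C)C)c1[Li]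
F13 | step 16 | (E)-3-[4-(triisopropylsilyloxy)phenyl]acrylaldehyde | O=C/C=C/c1ccc(O[Si](C(C)C)(C(C)C)C(C)C)cc1
F14 | step 16 | (E)-1-{6-methoxy-3-[(1E,3R,5S)-1,7-di-Ar-5-(triisopropylsilyloxy)hept-1-en-3-yl]-2,4-bis(triisopropylsilyloxy)phenyl}-3-Ar-prop-2-en-1-ol (carbinol epimers) | COc1cc(O[Si](C(C)C)(C(C)C)C(C)C)c([C@@H](/C=C/c2ccc(O[Si](C(C)C)(C(C)C)C(C)C)cc2)C[C@@H](O[Si](C(C)C)(C(C)C)C(C)C)CCc2ccc(O[Si](C(C)C)(C(C)C)C(C)C)cc2)c(O[Si](C(C)C)(C(C)C)C(C)C)c1C(O)/C=C/c1ccc(O[Si](C(C)C)(C(C)C)C(C)C)cc1
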